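The earlier runs and the new flask are simulated with made-up constants, and the scatter is random.

Read the earlier blue run as a single rate, and carry that rate over to the smaller charges made with the same catalyst.

the same everywhere: free catalyst 1.7 mM

|  | substrate | remark | time |
|---|---|---|---|
| blue | 150 mM | run made earlier |  |
| birch | 30 mM |  | 15 min |
| elm | 40 mM |  | 15 min |
| ash | 60 mM |  | 15 min |
| larch | 100 mM |  | 15 min |

- blue (time / min: target / %, substrate / %): 4.00: 5.1, 94.3; 8.00: 12.3, 85.4; 12.0: 12.2, 83.2; 15.0: 13.4, 76.9

(readings scatter by 1 percentage point)

- amount of target at the end, in percent of the substrate charged for birch, elm, ash, larch, in this order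
- the shape of the row from first to last (falls all the way / falls, then rises / rises, then falls / hardly changes / rises all the way)

- what is said of target includes idle complex
- steps thought possible: substrate + free catalyst -> catalyst intermediate A; catalyst intermediate A -> catalyst intermediate B; catalyst intermediate B <-> free catalyst + target; target -> over-reaction product; free catalyst + target <-> idle complex
- "hardly changes" means that all values lie within two and a half points (for a concentration: within two and a half percent of the largest)

In blue, substrate falls at 2.14 mM min⁻¹ up to 4.00 min and at 2.37 mM min⁻¹ after it, which shows no slowing beyond the scatter of 1 percentage point in a reading. Meanwhile substrate has dropped to 76.9% of its charge and target has risen to 13.4%, yet as a reading the later rate stands above the earlier one, so I put the slowing from the two together at a factor of about 1. My judgement, which this run cannot prove, is that the catalyst works at a ceiling, zero order in substrate, of 2.31 mM min⁻¹. Ceiling times 15 min gives 34.6 mM. I call this the reach: the substrate I reckon this catalyst charge turns over in that time, as long as substrate lasts.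

A second factor acts on target. Of the substrate blue has used, 58.0% stands as target. I book the missing part as over-reaction product, since it is more than the catalyst could hold. Elm, ash and larch are charged above the reach, so each gets share times reach over charge: 50.2%, 33.5% and 20.1%. Birch is charged below the reach, so substrate is its limiting reagent, reckoned to be used up near 13.0 min, and I give it the plain share, 58.0%.

The forecast, lower than my row at each point, gives 36%, 33%, 27% and 19%, holding that “the percentage falls with charge”. The flask gives 60.1%, 52.1%, 35.2% and 21.2%, a row that falls all the way, between 1.1 points and 2.1 points above mine.

    substrate + free catalyst → catalyst intermediate A (k = 9400 M⁻¹ min⁻¹)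
    catalyst intermediate A → catalyst intermediate B (k = 1.30 min⁻¹)
    catalyst intermediate B ⇌ free catalyst + target (K = 0.0160 M, k = 110 min⁻¹)
    target → over-reaction product (k = 0.0620 min⁻¹)
    free catalyst + target ⇌ idle complex (K = 51.0 M⁻¹, k = 12.0 M⁻¹ min⁻¹)

Larch turned over 34.3 mM of substrate and elm 33.8 mM, each close to the reach, while birch fell under a fiftieth of its charge at 13.4 min. With larch's substrate as charged, free catalyst is captured at 940 min⁻¹, far faster than catalyst intermediate A moves on at 1.3 min⁻¹, and at 7.50 min larch holds 98.5% of its catalyst as catalyst intermediate A, the resting state.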